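The runs are simulated with constants of no real substance, and the scatter is random.

**Minutes: three flasks, one electrophile charge**

The ratio of nucleophile charges, summer over winter, is 1.62, and the chair opened by noting that target at 1.33 h stands between those runs at 1.66 as read, within the scatter of so small a reading, so she took the early rate of target to follow nucleophile concentration at first order.

| flask | electrophile | nucleophile | remark | time |
|---|---|---|---|---|
| winter | 28 mM | 24 mM | run made earlier |  |
| summer | 28 mM | 39 mM | run made earlier |  |
| ochre | 28 mM | 34.0 mM |  | 6.0 h |
| grey | 28 mM | 44.0 mM |  | 6.0 h |
| teal | 28 mM | 57.0 mM |  | 6.0 h |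

| run | time / h | electrophile / % | target / % |
|---|---|---|---|
| winter | 0.417 | 96.0 | 1.6 |
| winter | 1.33 | 88.4 | 7.7 |
| winter | 2.00 | 83.0 | 11.9 |
| winter | 3.00 | 78.5 | 15.5 |
| winter | 5.00 | 67.9 | 21.2 |
| winter | 6.00 | 64.7 | 23.8 |
| summer | 0.500 | 93.0 | 4.9 |
| summer | 0.833 | 88.2 | 8.9 |
| summer | 1.33 | 83.1 | 12.8 |
| summer | 2.00 | 77.4 | 18.9 |
| summer | 4.00 | 63.5 | 28.9 |
| summer | 6.00 | 54.5 | 34.7 |

(readings scatter by 0.5 percentage points)



- which of these there is most of at the end, counted by the electrophile in it, ochre (electrophile / target)
- which of these there is most of at the end, counted by the electrophile in it, grey (electrophile / target)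
- which of these there is most of at the end, counted by the electrophile in it, teal (electrophile / target)
- the largest of these amounts at the end, in percent of the electrophile charged, ochre
- the largest of these amounts at the end, in percent of the electrophile charged, grey
- the largest of these amounts at the end, in percent of the electrophile charged, teal

A colleague objected that the ratio of targets at the end is 1.46. The chair answered that summer holds less electrophile then, 54.5% against 64.7%, so target must be divided by mean electrophile as well.

As secretary I divided end target by the mean of charged and final electrophile, by the nucleophile charged and by the time. That gave 0.00201 mM⁻¹ h⁻¹ for winter and 0.00192 mM⁻¹ h⁻¹ for summer. Their mean, 0.00196 mM⁻¹ h⁻¹, is the charge constant; multiplied by a nucleophile charge it serves my reckoning as a pseudo-first-order constant.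

The colleague added that electrophile plus target falls short of the charge by 11 percentage points in winter and 11 points in summer, so I carried the mean shortfall, 11 points, into each flask. For each flask I set target equal to the charge constant times nucleophile charge times time times mean electrophile, took final electrophile as the charge less shortfall less target, and solved the two together. My reckoning gives ochre electrophile 57.3%, grey electrophile 50.0% and teal target 47.5%.

The forecast named electrophile at 57% for ochre, electrophile at 51% for grey and target at 47% for teal, a point above me on grey. Its words on teal: “Teal crosses over narrowly to target”.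

**Result.** Ochre gave electrophile at 57.6%, grey electrophile at 51.0%, teal target at 48.8%.

    electrophile + nucleophile → acid set free + target (k = 8.60 × 10⁻⁴ L mol⁻¹ s⁻¹)
    nucleophile + acid set free ⇌ protonated nucleophile, settled at all times (K = 95000 L mol⁻¹)
    nucleophile ⇌ dormant form (K = 0.230, k = 2.20 × 10⁻⁶ s⁻¹)
    2 electrophile → self-condensation product (k = 1.50 × 10⁻⁴ L mol⁻¹ s⁻¹)

With teal's final electrophile of 43.2%, the charge constant gives target 48.1% against 48.8%. On grey raised to 75 mM of nucleophile, with 34.0% electrophile, it gives 59.2% against 59.4%. Grey at 44.0 mM shows the other verdict: electrophile 51.0%, target 39.9%. In teal, by 3.00 h, electrophile and nucleophile had made 33.4% target while protonated nucleophile reached 9.36 mM and self-condensation product 5.56%. By 6.00 h, with 49.1% of teal's nucleophile charge still free, protonated nucleophile stood at 13.7 mM and self-condensation product at 7.96%.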